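**Plan**
1. Retrosynthesis: after removal of two silyl groups, one cascade cuts both the C7'–aryl bond and the ring bond C8–C8', giving aryl bromide 9 and the acyclic epoxy allyl ether 7. Compound 7 is then cut at the O–C9' allyl ether bond, at the C8–C9 oxirane and at C7–C8 (vinyl addition to syringaldehyde).
2. Forward: silylated syringaldehyde → vinyl carbinol → epoxy alcohol → allyl ether, all acyclic and carrying only the first aryl ring. The oxolane ring and the second aryl ring arrive together in step 6, and desilylation ends the route.
3. Enabling feature: C7' is an exocyclic CH2 on ring carbon C8', the neighbouring ring carbon C8 carries the C9 hydroxymethyl group, and ring oxygen O1 joins C7 to C9'. This is the imprint of a C8 radical (from a C8–C9 oxirane) closing 5-exo onto an O-allyl group on C7, which leaves C7' as a primary radical for nickel-mediated arylation.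
4. Stereochemistry: C7 is selected by Sharpless kinetic resolution with D-(−)-DIPT. C8 and C8' follow from C7 in the chair-like 5-exo transition state (7,8-trans, 8,8'-cis).

Key step: step 6

Remark: lignan numbering is used (C7, C8, C9 on the side of the ring-bound aryl group; C7', C8', C9' on the benzyl side). The oxirane carbon C8 becomes a planar radical in step 6, so its configuration in 5 and 7 does not reach the target. In the SMILES of 10 and 11 the cyclopentadienyl rings on titanium are drawn sigma-bonded.

**Step 1**
Reactants: 1 syringaldehyde
Product: 2 3,5-dimethoxy-4-(triisopropylsilyloxy)benzaldehyde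
Conditions: TIPSCl, imidazole, DMAP (cat.), DMF, rt
Reagents that add atoms: triisopropylsilyl chloride, CC(C)[Si](Cl)(C(C)C)C(C)C
Why: O-silylation of the acidic phenol should proceed cleanly, and the bulky silyl ether is chosen to survive Grignard, alkoxide and reductive conditions and to leave under fluoride at the end.

**Step 2**
Reactants: 2 3,5-dimethoxy-4-(triisopropylsilyloxy)benzaldehyde; 3 vinylmagnesium bromide
Product: 4 rac-1-[3,5-dimethoxy-4-(triisopropylsilyloxy)phenyl]prop-2-en-1-ol
Conditions: THF, −78 to 0 °C; then H2O
Reagents that add atoms: none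
Why: Grignard 1,2-addition to the aryl aldehyde installs C8 and C9 as a vinyl group and gives the racemic secondary allylic alcohol required for resolution.

**Step 3**
Reactants: 4 rac-1-[3,5-dimethoxy-4-(triisopropylsilyloxy)phenyl]prop-2-en-1-ol
Product: 5 (R)-[3,5-dimethoxy-4-(triisopropylsilyloxy)phenyl][(2S)-oxiran-2-yl]methanol
Conditions: Ti(OiPr)4 (20 mol%), D-(−)-DIPT (25 mol%), TBHP (0.45 equiv), 4 Å MS, CH2Cl2, −20 °C
Reagents that add atoms: tert-butyl hydroperoxide, CC(C)(C)OO
Why: Sharpless kinetic resolution, in which the titanium–D-(−)-tartrate catalyst should epoxidize only the (S)-enantiomer of 4 (carbinol hydrogen on the face of oxygen delivery) and do so erythro-selectively, so that sub-stoichiometric TBHP converts that enantiomer into 5 and leaves the (R)-alcohol to be separated; this selection fixes C7.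

**Step 4**
Reactants: 5 (R)-[3,5-dimethoxy-4-(triisopropylsilyloxy)phenyl][(2S)-oxiran-2-yl]methanol; 6 allyl bromide
Product: 7 (2S)-2-[(R)-(allyloxy)[3,5-dimethoxy-4-(triisopropylsilyloxy)phenyl]methyl]oxirane
Conditions: NaH, Bu4NI (cat.), THF, 0 °C to rt
Reagents that add atoms: none
Why: Williamson etherification of the secondary alkoxide with a reactive allylic halide in an aprotic medium should outpace Payne rearrangement and leaves C7 untouched, since only the O–H bond reacts.

**Step 5**
Reactants: 8 4-bromo-2,6-dimethoxyphenol
Product: 9 (4-bromo-2,6-dimethoxyphenoxy)triisopropylsilane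
Conditions: TIPSCl, imidazole, DMF, rt
Reagents that add atoms: triisopropylsilyl chloride, CC(C)[Si](Cl)(C(C)C)C(C)C
Why: O-silylation masks the acidic phenol of the aryl bromide so that it cannot quench organotitanium or organonickel intermediates in step 6.

**Step 6**
Reactants: 7 (2S)-2-[(R)-(allyloxy)[3,5-dimethoxy-4-(triisopropylsilyloxy)phenyl]methyl]oxirane; 9 (4-bromo-2,6-dimethoxyphenoxy)triisopropylsilane
Product: 12 [(2S,3R,4R)-2-[3,5-dimethoxy-4-(triisopropylsilyloxy)phenyl]-4-[3,5-dimethoxy-4-(triisopropylsilyloxy)benzyl]oxolan-3-yl]methanol, via titanoxy secondary radical 10 (not isolated), via cyclized primary radical 11 (not isolated)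
Conditions: NiCl2·dme (10 mol%), 4,4'-di-tert-butyl-2,2'-bipyridine (10 mol%), Cp2TiCl2 (20 mol%), Mn powder (3 equiv), Et3N·HCl (1.5 equiv), DMPU, rt
Reagents that add atoms: none
Why: Proposed new method: Mn reduces Cp2TiCl2 to Cp2TiCl (trivalent titanium), which opens the oxirane of 7 by single-electron transfer at the more substituted carbon to give the β-titanoxy secondary radical 10; this 3-oxa-5-hexenyl radical closes the oxolane ring by 5-exo-trig attack on the allyl ether (new C8–C8' bond), the resulting primary C7' radical 11 is captured by the aryl nickel bromide (divalent nickel) formed from 9 and zerovalent nickel, reductive elimination from trivalent nickel forges the C7'–aryl bond, and Et3N·HCl protonates the titanium alkoxide to free the C9 alcohol and turn titanium over. The closest known reaction types are the Nugent–RajanBabu radical cyclization of epoxy allyl ethers with Cp2TiCl, the nickel/titanium co-catalysed reductive arylation of epoxides with aryl bromides, and the nickel-catalysed reductive cyclization–arylation of alkene-tethered alkyl halides; their merger into one cascade that starts from an epoxide is the untested part. Both new stereocentres arise in the ring closure: in a Beckwith–Houk chair-like transition state the C7 aryl group sits pseudo-equatorial, the CH2OTi arm on the planar radical carbon turns away from it (7,8-trans) and ends cis to the new exocyclic CH2 (8,8'-cis), so C8 and C8' are controlled by the C7 stereocentre, which is never a radical site. The step needs cyclization of 10 to outrun its bimolecular capture by aryl nickel (direct arylation at C8) or by a second Cp2TiCl (deoxygenation to the alkene), which the fast unimolecular closure of an oxygen-tethered hexenyl radical and the low catalyst loadings should secure; it also needs 11 to be arylated and not reduced, for which an unhindered primary radical is the most favourable case for nickel capture.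

**Step 7**
Reactants: 12 [(2S,3R,4R)-2-[3,5-dimethoxy-4-(triisopropylsilyloxy)phenyl]-4-[3,5-dimethoxy-4-(triisopropylsilyloxy)benzyl]oxolan-3-yl]methanol
Product: 13 (+)-(7S,8R,8'R)-5,5'-dimethoxylariciresinol
Conditions: TBAF, AcOH, THF, 0 °C to rt
Reagents that add atoms: none
Why: Fluoride-induced cleavage of both aryl silyl ethers, buffered with acetic acid so that no free phenoxide can open the 2-aryloxolane through a quinone methide, should release the target without touching C7, C8 or C8'.

**Compound list**
1 | syringaldehyde (4-hydroxy-3,5-dimethoxybenzaldehyde) | COc1cc(C=O)cc(OC)c1O | starting material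
2 | 3,5-dimethoxy-4-(triisopropylsilyloxy)benzaldehyde | COc1cc(C=O)cc(OC)c1O[Si](C(C)C)(C(C)C)C(C)C | intermediate
3 | vinylmagnesium bromide | C=C[Mg]Br | starting material
4 | rac-1-[3,5-dimethoxy-4-(triisopropylsilyloxy)phenyl]prop-2-en-1-ol | C=CC(O)c1cc(OC)c(O[Si](C(C)C)(C(C)C)C(C)C)c(OC)c1 | intermediate
5 | (R)-[3,5-dimethoxy-4-(triisopropylsilyloxy)phenyl][(2S)-oxiran-2-yl]methanol | O[C@H](c1cc(OC)c(O[Si](C(C)C)(C(C)C)C(C)C)c(OC)c1)[C@@H]2CO2 | intermediate
6 | allyl bromide | C=CCBr | starting material
7 | (2S)-2-[(R)-(allyloxy)[3,5-dimethoxy-4-(triisopropylsilyloxy)phenyl]methyl]oxirane | C=CCO[C@H](c1cc(OC)c(O[Si](C(C)C)(C(C)C)C(C)C)c(OC)c1)[C@@H]2CO2 | intermediate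
8 | 4-bromo-2,6-dimethoxyphenol | COc1cc(Br)cc(OC)c1O | starting material
9 | (4-bromo-2,6-dimethoxyphenoxy)triisopropylsilane | COc1cc(Br)cc(OC)c1O[Si](C(C)C)(C(C)C)C(C)C | intermediate
10 | β-titanoxy secondary radical at C8 (chlorobis(cyclopentadienyl)titanium alkoxide on C9, allyl ether intact) | C=CCO[C@H](c1cc(OC)c(O[Si](C(C)C)(C(C)C)C(C)C)c(OC)c1)[CH]CO[Ti](Cl)(C2C=CC=C2)C3C=CC=C3 | intermediate
11 | cyclized primary radical at C7' on the (2S,3R,4R)-oxolane (titanium alkoxide on C9) | [CH2][C@H]1CO[C@H](c2cc(OC)c(O[Si](C(C)C)(C(C)C)C(C)C)c(OC)c2)[C@H]1CO[Ti](Cl)(C3C=CC=C3)C4C=CC=C4 | intermediate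
12 | [(2S,3R,4R)-2-[3,5-dimethoxy-4-(triisopropylsilyloxy)phenyl]-4-[3,5-dimethoxy-4-(triisopropylsilyloxy)benzyl]oxolan-3-yl]methanol | COc1cc(C[C@H]2CO[C@H](c3cc(OC)c(O[Si](C(C)C)(C(C)C)C(C)C)c(OC)c3)[C@H]2CO)cc(OC)c1O[Si](C(C)C)(C(C)C)C(C)C | intermediate
13 | (+)-(7S,8R,8'R)-5,5'-dimethoxylariciresinol | COc1cc(C[C@H]2CO[C@H](c3cc(OC)c(O)c(OC)c3)[C@H]2CO)cc(OC)c1O | target

**Step count**
Total steps: 7. Longest linear sequence: 6 steps (1, 2, 3, 4, 6, 7); step 5 is a one-step side branch.

**Steps most likely to fail**

Step 6 (Proposed new method). The two catalytic cycles may fail to mesh. The uncyclized radical may be arylated or deoxygenated before ring closure, or the cyclized primary radical may be reduced to a methyl group by titanium before nickel intercepts it. Fallback with known chemistry, setting out from 7: stoichiometric Cp2TiCl (from Cp2TiCl2 and Zn dust, THF, rt) effects the same epoxide opening and 5-exo closure. The cyclized radical is reduced by a second Cp2TiCl to the alkyl titanium species (tetravalent titanium), and an iodine quench should give [(2S,3R,4R)-2-[3,5-dimethoxy-4-(triisopropylsilyloxy)phenyl]-4-(iodomethyl)oxolan-3-yl]methanol F1. The primary iodide of F1 is then joined to aryl bromide 9 by nickel-catalysed cross-electrophile coupling (NiI2, 4,4'-di-tert-butyl-2,2'-bipyridine, Zn dust, NaI, pyridine, DMPU, 60 °C). The route is rejoined at 12.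

Step 3. Rate discrimination between the enantiomers may be insufficient for a slowly epoxidized terminal vinyl carbinol, and conversion may overrun, so that the epoxy alcohol is isolated with eroded enantiopurity. Ionization of the electron-rich benzylic alcohol by the Lewis acid could add to the loss. Fallback, setting out from 4: acylative kinetic resolution with immobilized Candida antarctica lipase B and vinyl acetate (MTBE, 30 °C) should acetylate the (R)-enantiomer to (R)-1-[3,5-dimethoxy-4-(triisopropylsilyloxy)phenyl]prop-2-en-1-yl acetate F3. Run past half conversion, it should leave (S)-1-[3,5-dimethoxy-4-(triisopropylsilyloxy)phenyl]prop-2-en-1-ol F2 in high enantiopurity. F2 is then epoxidized to completion by hydroxyl-directed epoxidation with Ti(OiPr)4, D-(−)-DIPT and TBHP in the matched sense, where selectivity no longer depends on conversion. The route is rejoined at 5.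

Step 4. The sodium alkoxide may undergo Payne rearrangement to the isomeric aryl-substituted epoxide, or accept the silyl group from the aryl oxygen, before it is allylated. Fallback, setting out from 5: neutral Tsuji–Trost O-allylation with allyl tert-butyl carbonate (Pd2(dba)3, 1,4-bis(diphenylphosphino)butane, THF, 60 °C) delivers the allyl group through a π-allyl palladium intermediate without a stoichiometric free alkoxide. The route is rejoined at 7; this fallback makes no new compound (F0).

**Further compounds**
F1 | step 6 | [(2S,3R,4R)-2-[3,5-dimethoxy-4-(triisopropylsilyloxy)phenyl]-4-(iodomethyl)oxolan-3-yl]methanol | IC[C@H]1CO[C@H](c2cc(OC)c(O[Si](C(C)C)(C(C)C)C(C)C)c(OC)c2)[C@H]1CO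
F2 | step 3 | (S)-1-[3,5-dimethoxy-4-(triisopropylsilyloxy)phenyl]prop-2-en-1-ol | O[C@H](c1cc(OC)c(O[Si](C(C)C)(C(C)C)C(C)C)c(OC)c1)C=C
F3 | step 3 | (R)-1-[3,5-dimethoxy-4-(triisopropylsilyloxy)phenyl]prop-2-en-1-yl acetate | CC(=O)O[C@@H](c1cc(OC)c(O[Si](C(C)C)(C(C)C)C(C)C)c(OC)c1)C=C
F0 | step 4 | none | none
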